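**Strategy.** The route rests on cutting the bond between the guaiacyl ring and C2 of the dihydrobenzofuran ring. It exploits that, with the C3 hydroxymethyl raised to an ester, the O1–C2=C3–C=O array of a flat benzofuran-3-carboxylate is a vinylogous carbonate whose C2 is electrophilic. A Rh(I)/chiral-diene conjugate arylation with a guaiacyl boronic acid should dearomatize the furan ring, set C2 under ligand control and, after base equilibration of the C3 epimers, deliver the trans-2,3-disubstituted ring in one operation. The precursor is an achiral 5-bromo-7-benzyloxybenzofuran ester; the bromide later carries the (2S)-flavanone through a second ligand-controlled chromone arylation.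

Key step: step 4

Assumption: the hand of the chiral diene in step 9 and in the preparation of F6 is assigned by analogy with enone and chromone arylations; it would be checked on a model substrate and the antipodal diene, equally available, used if needed. For step 4, the diene enantiomer that leads to 2R would be assigned by a test on a model substrate.

**Step 1**
Reactants: 1 2,3-dihydroxybenzaldehyde
Product: 2 3-(benzyloxy)-2-hydroxybenzaldehyde
Conditions: NaH (2.2 equiv), DMSO, rt; then BnBr (1.0 equiv), rt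
Reagents that add atoms: benzyl bromide BrCc1ccccc1
Why: Williamson etherification of the dianion, in which the 2-phenoxide is stabilised by conjugation with the formyl group, so the more nucleophilic 3-phenoxide should be benzylated selectively.

**Step 2**
Reactants: 2 3-(benzyloxy)-2-hydroxybenzaldehyde
Product: 3 3-(benzyloxy)-5-bromo-2-hydroxybenzaldehyde
Conditions: Br2 (1.05 equiv), NaOAc, AcOH, rt
Reagents that add atoms: bromine BrBr
Why: Electrophilic aromatic bromination at C5, which is para to the free phenol and meta to the aldehyde, as in the bromination of o-vanillin.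

**Step 3**
Reactants: 3 3-(benzyloxy)-5-bromo-2-hydroxybenzaldehyde; 4 ethyl diazoacetate
Product: 6 ethyl 7-(benzyloxy)-5-bromo-1-benzofuran-3-carboxylate, via cyclic hemiacetal 5 (not isolated)
Conditions: HBF4·OEt2 (10 mol %), CH2Cl2, rt, slow addition of 4; then conc. H2SO4, rt
Reagents that add atoms: none
Why: Acid-catalysed addition of the diazo ester to the aldehyde with 1,2-aryl shift (Roskamp-type homologation) should give the 2-aryl-3-oxopropanoate, which closes to hemiacetal 5 and is dehydrated to the benzofuran, leaving no stereocentre.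

**Step 4**
Reactants: 6 ethyl 7-(benzyloxy)-5-bromo-1-benzofuran-3-carboxylate; 7 [4-(benzyloxy)-3-methoxyphenyl]boronic acid
Product: 9 ethyl (2R,3R)-7-(benzyloxy)-2-[4-(benzyloxy)-3-methoxyphenyl]-5-bromo-2,3-dihydro-1-benzofuran-3-carboxylate (trans ester), via cis ester 8 (not isolated)
Conditions: 7 (2 equiv), [RhCl(C2H4)2]2 (2.5 mol %), Ph-bod* (5.5 mol %, enantiomer chosen for the (2R) product), aq. KOH (0.1 equiv), 1,4-dioxane/H2O 10:1, 60 °C; then DBU (0.3 equiv), rt
Reagents that add atoms: none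
Why: Proposed new method: transmetalation should give an aryl–Rh(I) diene species that inserts the polarised C2=C3 bond of the vinylogous carbonate with aryl delivery to C2, and hydrolysis of the resulting oxa-π-allyl rhodium releases the ester and Rh–OH. The closest known reaction type is the Hayashi–Miyaura asymmetric 1,4-addition of arylboronic acids to chromones and coumarins, here extended to a benzofuran whose furan ring is thereby dearomatised; no ring is closed. C2 is set by the chiral diene, which selects the face of the flat heteroarene, whereas C3 is first formed as an epimer mixture on protonation and is funnelled by DBU through the ester enolate into the trans isomer, in which the 2-aryl and 3-ester groups avoid each other. syn-Insertion leaves the C2–H anti to rhodium, so β-hydride elimination back to a 2-arylbenzofuran should be shut off. The step needs chemoselectivity for the boronic acid over the aryl bromide, which Rh(I) does not insert, and only mild base, so that the C3 enolate does not expel the O1 phenoxide and erase C2.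

**Step 5**
Reactants: 9 ethyl (2R,3R)-7-(benzyloxy)-2-[4-(benzyloxy)-3-methoxyphenyl]-5-bromo-2,3-dihydro-1-benzofuran-3-carboxylate
Product: 10 [(2R,3S)-7-(benzyloxy)-2-[4-(benzyloxy)-3-methoxyphenyl]-5-bromo-2,3-dihydro-1-benzofuran-3-yl]methanol
Conditions: DIBAL-H (3 equiv), CH2Cl2, −78 → 0 °C; Rochelle salt work-up
Reagents that add atoms: none
Why: Hydride reduction of the ester to the primary alcohol under non-basic conditions, which fixes C3, leaves C2 and the aryl bromide untouched, and removes the ester before any ketone is present.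

**Step 6**
Reactants: 10 [(2R,3S)-7-(benzyloxy)-2-[4-(benzyloxy)-3-methoxyphenyl]-5-bromo-2,3-dihydro-1-benzofuran-3-yl]methanol
Product: 11 [(2R,3S)-7-(benzyloxy)-2-[4-(benzyloxy)-3-methoxyphenyl]-3-(hydroxymethyl)-2,3-dihydro-1-benzofuran-5-yl]boronic acid
Conditions: B2(OH)4 (3 equiv), XPhos Pd G2 (2 mol %), XPhos (4 mol %), KOAc (3 equiv), EtOH, 80 °C
Reagents that add atoms: tetrahydroxydiboron OB(O)B(O)O
Why: Miyaura-type Pd-catalysed borylation of the aryl bromide with tetrahydroxydiboron should give the boronic acid directly, the benzyl ethers, free alcohol and both stereocentres being inert to KOAc in ethanol.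

**Step 7**
Reactants: 12 1-(2,4,6-trihydroxyphenyl)ethanone
Product: 13 1-[2,4-bis(benzyloxy)-6-hydroxyphenyl]ethanone
Conditions: BnBr (2.1 equiv), K2CO3 (2.2 equiv), DMF, rt
Reagents that add atoms: benzyl bromide BrCc1ccccc1
Why: Williamson etherification in which two hydroxyls are benzylated while the last one, hydrogen-bonded to the acetyl group, should stay free.

**Step 8**
Reactants: 13 1-[2,4-bis(benzyloxy)-6-hydroxyphenyl]ethanone
Product: 15 5,7-bis(benzyloxy)-4H-chromen-4-one, via enaminone 14 (not isolated)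
Conditions: Me2NCH(OMe)2 (3 equiv), toluene, 90 °C; then conc. HCl, CH2Cl2, 40 °C
Reagents that add atoms: N,N-dimethylformamide dimethyl acetal COC(OC)N(C)C
Why: Condensation of the methyl ketone with the amide acetal gives enaminone 14, and acid-promoted addition of the phenol with loss of dimethylamine closes the pyranone ring (enaminone route to chromones).

**Step 9**
Reactants: 11 [(2R,3S)-7-(benzyloxy)-2-[4-(benzyloxy)-3-methoxyphenyl]-3-(hydroxymethyl)-2,3-dihydro-1-benzofuran-5-yl]boronic acid; 15 5,7-bis(benzyloxy)-4H-chromen-4-one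
Product: 16 (2S)-5,7-bis(benzyloxy)-2-[(2R,3S)-7-(benzyloxy)-2-[4-(benzyloxy)-3-methoxyphenyl]-3-(hydroxymethyl)-2,3-dihydro-1-benzofuran-5-yl]-2,3-dihydro-4H-chromen-4-one
Conditions: 15 (2 equiv), [RhCl(C2H4)2]2 (2.5 mol %), (S,S)-Ph-bod* (5.5 mol %), aq. KOH (0.1 equiv), toluene/H2O, 30 °C
Reagents that add atoms: none
Why: Hayashi–Miyaura asymmetric 1,4-addition of an arylboronic acid to a chromone, in which the chiral diene selects the face of chromone C2 and sets the (2S) flavanone centre independently of the remote dihydrobenzofuran centres, while low base loading at 30 °C should avoid retro-oxa-Michael opening.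

**Step 10**
Reactants: 16 (2S)-5,7-bis(benzyloxy)-2-[(2R,3S)-7-(benzyloxy)-2-[4-(benzyloxy)-3-methoxyphenyl]-3-(hydroxymethyl)-2,3-dihydro-1-benzofuran-5-yl]-2,3-dihydro-4H-chromen-4-one
Product: 17 silyhermin B, (2S)-5,7-dihydroxy-2-[(2R,3S)-7-hydroxy-2-(4-hydroxy-3-methoxyphenyl)-3-(hydroxymethyl)-2,3-dihydro-1-benzofuran-5-yl]-2,3-dihydro-4H-chromen-4-one
Conditions: H2 (1 atm), 10% Pd/C, EtOAc/MeOH 1:1, rt, stopped at complete debenzylation
Reagents that add atoms: none
Why: Catalytic hydrogenolysis of the four aryl benzyl ethers, which should be cleaved faster than the two cyclic benzylic C–O bonds and the aryl ketone, under neutral conditions that touch no stereocentre.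

**Compound list**
1 | 2,3-dihydroxybenzaldehyde | O=Cc1cccc(O)c1O | starting material
2 | 3-(benzyloxy)-2-hydroxybenzaldehyde | O=Cc1cccc(OCc2ccccc2)c1O | intermediate
3 | 3-(benzyloxy)-5-bromo-2-hydroxybenzaldehyde | O=Cc1cc(Br)cc(OCc2ccccc2)c1O | intermediate
4 | ethyl diazoacetate | CCOC(=O)C=[N+]=[N-] | starting material
5 | ethyl 7-(benzyloxy)-5-bromo-2-hydroxy-2,3-dihydro-1-benzofuran-3-carboxylate (cyclic hemiacetal, diastereomer mixture) | CCOC(=O)C1C(O)Oc2c(OCc3ccccc3)cc(Br)cc21 | intermediate (not isolated)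
6 | ethyl 7-(benzyloxy)-5-bromo-1-benzofuran-3-carboxylate | CCOC(=O)c1coc2c(OCc3ccccc3)cc(Br)cc12 | intermediate
7 | [4-(benzyloxy)-3-methoxyphenyl]boronic acid | COc1cc(B(O)O)ccc1OCc1ccccc1 | starting material
8 | ethyl (2R,3S)-7-(benzyloxy)-2-[4-(benzyloxy)-3-methoxyphenyl]-5-bromo-2,3-dihydro-1-benzofuran-3-carboxylate (cis ester) | COc1cc([C@@H]2Oc3c(OCc4ccccc4)cc(Br)cc3[C@@H]2C(=O)OCC)ccc1OCc1ccccc1 | intermediate (not isolated)
9 | ethyl (2R,3R)-7-(benzyloxy)-2-[4-(benzyloxy)-3-methoxyphenyl]-5-bromo-2,3-dihydro-1-benzofuran-3-carboxylate (trans ester) | COc1cc([C@@H]2Oc3c(OCc4ccccc4)cc(Br)cc3[C@H]2C(=O)OCC)ccc1OCc1ccccc1 | intermediate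
10 | [(2R,3S)-7-(benzyloxy)-2-[4-(benzyloxy)-3-methoxyphenyl]-5-bromo-2,3-dihydro-1-benzofuran-3-yl]methanol | COc1cc([C@@H]2Oc3c(OCc4ccccc4)cc(Br)cc3[C@H]2CO)ccc1OCc1ccccc1 | intermediate
11 | [(2R,3S)-7-(benzyloxy)-2-[4-(benzyloxy)-3-methoxyphenyl]-3-(hydroxymethyl)-2,3-dihydro-1-benzofuran-5-yl]boronic acid | COc1cc([C@@H]2Oc3c(OCc4ccccc4)cc(B(O)O)cc3[C@H]2CO)ccc1OCc1ccccc1 | intermediate
12 | 1-(2,4,6-trihydroxyphenyl)ethanone | CC(=O)c1c(O)cc(O)cc1O | starting material
13 | 1-[2,4-bis(benzyloxy)-6-hydroxyphenyl]ethanone | CC(=O)c1c(O)cc(OCc2ccccc2)cc1OCc1ccccc1 | intermediate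
14 | (E)-1-[2,4-bis(benzyloxy)-6-hydroxyphenyl]-3-(dimethylamino)prop-2-en-1-one (enaminone) | CN(C)/C=C/C(=O)c1c(O)cc(OCc2ccccc2)cc1OCc1ccccc1 | intermediate (not isolated)
15 | 5,7-bis(benzyloxy)-4H-chromen-4-one | O=c1ccoc2cc(OCc3ccccc3)cc(OCc3ccccc3)c12 | intermediate
16 | (2S)-5,7-bis(benzyloxy)-2-[(2R,3S)-7-(benzyloxy)-2-[4-(benzyloxy)-3-methoxyphenyl]-3-(hydroxymethyl)-2,3-dihydro-1-benzofuran-5-yl]-2,3-dihydro-4H-chromen-4-one | COc1cc([C@@H]2Oc3c(OCc4ccccc4)cc([C@@H]4CC(=O)c5c(OCc6ccccc6)cc(OCc6ccccc6)cc5O4)cc3[C@H]2CO)ccc1OCc1ccccc1 | intermediate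
17 | silyhermin B, (2S)-5,7-dihydroxy-2-[(2R,3S)-7-hydroxy-2-(4-hydroxy-3-methoxyphenyl)-3-(hydroxymethyl)-2,3-dihydro-1-benzofuran-5-yl]-2,3-dihydro-4H-chromen-4-one | COc1cc([C@@H]2Oc3c(O)cc([C@@H]4CC(=O)c5c(O)cc(O)cc5O4)cc3[C@H]2CO)ccc1O | target

**Step count.** Total: 10 steps. Longest linear sequence: 8 steps (steps 1–6, 9, 10); the chromone branch is steps 7–8.

**Steps most likely to fail**

1. Step 4 (the labelled step). Insertion of the aryl–rhodium into the aromatic C2=C3 bond may be too slow, so that protodeboronation of the boronic acid takes over, or the diene may give poor facial selectivity. The fallback uses known reaction types only, sets out from boronic acid 7 and comes back at alcohol 10; the same aryl–carbon bond is made on a chromone and the ring is contracted afterwards. Commercial 1-(2,3-dihydroxyphenyl)ethanone F1 is benzylated at the non-chelated 3-hydroxyl (BnBr, K2CO3, DMF) to 1-[3-(benzyloxy)-2-hydroxyphenyl]ethanone F2. Bromination para to the phenol (Br2, NaOAc, AcOH) gives 1-[3-(benzyloxy)-5-bromo-2-hydroxyphenyl]ethanone F3. Condensation with DMF dimethyl acetal gives (E)-1-[3-(benzyloxy)-5-bromo-2-hydroxyphenyl]-3-(dimethylamino)prop-2-en-1-one F4, which HCl cyclises to 8-(benzyloxy)-6-bromo-4H-chromen-4-one F5. Hayashi–Miyaura addition of 7 to this chromone with Rh(I)/(R,R)-Ph-bod* should give (2R)-8-(benzyloxy)-2-[4-(benzyloxy)-3-methoxyphenyl]-6-bromo-2,3-dihydro-4H-chromen-4-one F6. Oxidative ring contraction of this flavanone with PhI(OAc)2 and H2SO4 in trimethyl orthoformate moves the fused aryl carbon from C4 to C3 and leaves C2 untouched. After DBU equilibration it should give methyl (2R,3R)-7-(benzyloxy)-2-[4-(benzyloxy)-3-methoxyphenyl]-5-bromo-2,3-dihydro-1-benzofuran-3-carboxylate F7, which DIBAL-H reduces to 10.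

2. Step 9. The valuable boronic acid may be lost to protodeboronation, insertion into the 5-alkoxychromone may be sluggish, or facial control may be incomplete. The fallback sets out from bromide 10 and acetophenone 13 and comes back at 16, building the flavanone by aldol and oxa-Michael chemistry instead. Bromine–lithium exchange (n-BuLi, 2.2 equiv, THF, −78 °C) and a DMF quench give (2R,3S)-7-(benzyloxy)-2-[4-(benzyloxy)-3-methoxyphenyl]-3-(hydroxymethyl)-2,3-dihydro-1-benzofuran-5-carbaldehyde F8. Claisen–Schmidt condensation with 13 (KOH, EtOH, rt) gives (E)-1-[2,4-bis(benzyloxy)-6-hydroxyphenyl]-3-[(2R,3S)-7-(benzyloxy)-2-[4-(benzyloxy)-3-methoxyphenyl]-3-(hydroxymethyl)-2,3-dihydro-1-benzofuran-5-yl]prop-2-en-1-one F9. NaOAc in refluxing EtOH closes the pyranone by oxa-Michael addition to give 16 together with its flavanone C2 epimer (2R)-5,7-bis(benzyloxy)-2-[(2R,3S)-7-(benzyloxy)-2-[4-(benzyloxy)-3-methoxyphenyl]-3-(hydroxymethyl)-2,3-dihydro-1-benzofuran-5-yl]-2,3-dihydro-4H-chromen-4-one F10. The two diastereomers are separated by preparative HPLC and the unwanted one is recycled through the chalcone equilibrium.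

3. Step 10. Hydrogenolysis may go on to cleave the benzylic C2–O bonds of the dihydrobenzofuran or the flavanone, or reduce the ketone. The fallback goes from 16 straight to 17 by Lewis-acid debenzylation instead of reduction: BCl3 with pentamethylbenzene as cation scavenger, CH2Cl2, −78 °C. This should leave the cyclic benzylic ethers, the ketone and the aryl methyl ether intact; no new compound is made (F0).

**Further compounds**
F1 | step 4 | 1-(2,3-dihydroxyphenyl)ethanone | CC(=O)c1cccc(O)c1O
F2 | step 4 | 1-[3-(benzyloxy)-2-hydroxyphenyl]ethanone | CC(=O)c1cccc(OCc2ccccc2)c1O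
F3 | step 4 | 1-[3-(benzyloxy)-5-bromo-2-hydroxyphenyl]ethanone | CC(=O)c1cc(Br)cc(OCc2ccccc2)c1O
F4 | step 4 | (E)-1-[3-(benzyloxy)-5-bromo-2-hydroxyphenyl]-3-(dimethylamino)prop-2-en-1-one | CN(C)/C=C/C(=O)c1cc(Br)cc(OCc2ccccc2)c1O
F5 | step 4 | 8-(benzyloxy)-6-bromo-4H-chromen-4-one | O=c1ccoc2c(OCc3ccccc3)cc(Br)cc12
F6 | step 4 | (2R)-8-(benzyloxy)-2-[4-(benzyloxy)-3-methoxyphenyl]-6-bromo-2,3-dihydro-4H-chromen-4-one | COc1cc([C@H]2CC(=O)c3cc(Br)cc(OCc4ccccc4)c3O2)ccc1OCc1ccccc1
F7 | step 4 | methyl (2R,3R)-7-(benzyloxy)-2-[4-(benzyloxy)-3-methoxyphenyl]-5-bromo-2,3-dihydro-1-benzofuran-3-carboxylate | COc1cc([C@@H]2Oc3c(OCc4ccccc4)cc(Br)cc3[C@H]2C(=O)OC)ccc1OCc1ccccc1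
F8 | step 9 | (2R,3S)-7-(benzyloxy)-2-[4-(benzyloxy)-3-methoxyphenyl]-3-(hydroxymethyl)-2,3-dihydro-1-benzofuran-5-carbaldehyde | COc1cc([C@@H]2Oc3c(OCc4ccccc4)cc(C=O)cc3[C@H]2CO)ccc1OCc1ccccc1
F9 | step 9 | (E)-1-[2,4-bis(benzyloxy)-6-hydroxyphenyl]-3-[(2R,3S)-7-(benzyloxy)-2-[4-(benzyloxy)-3-methoxyphenyl]-3-(hydroxymethyl)-2,3-dihydro-1-benzofuran-5-yl]prop-2-en-1-one | COc1cc([C@@H]2Oc3c(OCc4ccccc4)cc(/C=C/C(=O)c4c(O)cc(OCc5ccccc5)cc4OCc4ccccc4)cc3[C@H]2CO)ccc1OCc1ccccc1
F10 | step 9 | (2R)-5,7-bis(benzyloxy)-2-[(2R,3S)-7-(benzyloxy)-2-[4-(benzyloxy)-3-methoxyphenyl]-3-(hydroxymethyl)-2,3-dihydro-1-benzofuran-5-yl]-2,3-dihydro-4H-chromen-4-one | COc1cc([C@@H]2Oc3c(OCc4ccccc4)cc([C@H]4CC(=O)c5c(OCc6ccccc6)cc(OCc6ccccc6)cc5O4)cc3[C@H]2CO)ccc1OCc1ccccc1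
F0 | step 10 | none | none
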